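Late in Monday's run, from 27 h to 42 h, product climbs at 0.00153 M h⁻¹, although 0.289 M of starting material remains at the last reading.

| flask | starting material | partner | free catalyst | time |
|---|---|---|---|---|
| Monday's | 0.600 M | 1.20 M | 0.0600 M |  |
| Saturday's | 0.300 M | 1.20 M | 0.0600 M |  |
| Tuesday's | 0.600 M | 1.80 M | 0.0600 M |  |
| Thursday's | 0.600 M | 1.20 M | 0.0600 M | 250 h |

* how the opening rate goes with [starting material] round the charge of the Monday's run: the exponent of the rate at two percent of starting material gone to product (one fixed amount of product, the same in the runs compared)
* how the opening rate goes with [partner] round the charge of the Monday's run: the exponent of the rate at two percent of starting material gone to product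
* product in the Thursday's run at 250 h, as a share of the starting material charged

- Overall: starting material + partner -> product, with free catalyst as catalyst.
- Constant volume, constant temperature.
- Bound and free are read together.
- "The second partner" is partner.
- An order is taken over about fifteen percent of the charge, up and down.

| run | time / h | [product] / M |
|---|---|---|
| Monday's run | 1.7 | 0.0293 |
| Monday's run | 2.7 | 0.0632 |
| Monday's run | 4.2 | 0.1038 |
| Monday's run | 6.7 | 0.1520 |
| Monday's run | 11 | 0.2124 |
| Monday's run | 17 | 0.2578 |
| Monday's run | 27 | 0.2878 |
| Monday's run | 42 | 0.3108 |
| Saturday's run | 1.7 | 0.0251 |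
| Saturday's run | 2.7 | 0.0494 |
| Saturday's run | 4.2 | 0.0885 |
| Saturday's run | 6.7 | 0.1316 |
| Saturday's run | 11 | 0.1798 |
| Saturday's run | 17 | 0.2227 |
| Saturday's run | 27 | 0.2539 |
| Saturday's run | 42 | 0.2738 |
| Tuesday's run | 1.7 | 0.0408 |
| Tuesday's run | 2.7 | 0.0741 |
| Tuesday's run | 4.2 | 0.1169 |
| Tuesday's run | 6.7 | 0.1735 |
| Tuesday's run | 11 | 0.2367 |
| Tuesday's run | 17 | 0.2843 |
| Tuesday's run | 27 | 0.3252 |
| Tuesday's run | 42 | 0.3480 |

(each reading ± 0.002 M)

The readings draw Monday's curve from its start. Up to 1.7 h product averages 0.0172 M h⁻¹, and between the first two readings the slope is 0.0339 M h⁻¹, faster than the first average, so Monday's flask opens with a lag. The knee comes next: from 6.7 h to 11 h the slope is 0.0140 M h⁻¹, and from 17 h to 27 h it is 0.00300 M h⁻¹. Saturday's run opens with 0.300 M of starting material, close to what Monday's flask still holds at its last reading, yet its slope between the first two readings is 0.0243 M h⁻¹, far above Monday's late slope. At similar [starting material], then, Monday's late flask runs much slower than Saturday's opening one.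

The quantity to watch is the fading time, the time in which the late rate falls by a factor of e. Monday's two late slopes differ by a factor of 1.96 over the 12.5 h between their midpoints, which reads as 18.6 h. If the fading goes on, the product still to come after the last reading is the rate there times the fading time, 0.0191 M. Thursday's flask has Monday's charge, and the 208 h beyond the last reading far exceed the fading time. The reckoning here therefore puts the level at 0.330 M, or 55.0 % of the charge.

The forecast, for which “the catalyst appears to be dying”, gives orders of 0.2 in starting material and 0.55 in partner, and for Thursday's flask a higher share than this reckoning, 58 %.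

The flask gives orders of 0.13 in starting material and 0.32 in partner, both lower than the forecast's, and in Thursday's flask 53.2 % of the charge at 250 h.

active catalyst + starting material → catalyst-substrate complex (10.33 M⁻¹ h⁻¹); catalyst-substrate complex + partner → loaded catalyst (1.357 M⁻¹ h⁻¹); loaded catalyst → product + active catalyst (2.509 h⁻¹); free catalyst → active catalyst (1.548 h⁻¹); 2 partner → lost reagent (0.1782 M⁻¹ h⁻¹) By its loss step alone, partner at Monday's charge has a first half-life of 2.34 h. Thursday's product at 250 h lies 0.00861 M above Monday's last reading, less than the reckoned tail. On Saturday's late slopes the fading time reads 14.6 h, which, if the fading goes on, puts that flask's level at 0.285 M, or 95.0 % of its charge of starting material.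

The earlier runs and the new flask stem from a simulated flask with constants of no real substance; noise was put on by code.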